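A small charge of E can carry off little Z: if each Z lost takes one E, then teal, with 0.045 M of E on 0.50 M of Z, can lose at most 9.00 % of its Z.

| flask | Z | E | remark | time |
|---|---|---|---|---|
| teal | 0.50 M | 0.045 M | run made earlier |  |
| green | 0.50 M | 0.83 M | run made earlier |  |
| west | 0.50 M | 0.0800 M |  | 2.5 h |
| south-west | 0.50 M | 0.800 M |  | 2.5 h |
| north | 0.50 M | 1.00 M |  | 2.5 h |
| north-east | 0.50 M | 0.250 M |  | 2.5 h |

| run | time / h | J / % |
|---|---|---|
| teal | 0.167 | 31.9 |
| teal | 0.500 | 68.3 |
| teal | 0.833 | 80.3 |
| teal | 1.33 | 83.3 |
| teal | 2.00 | 82.7 |
| teal | 2.50 | 79.5 |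
| green | 0.167 | 29.0 |
| green | 0.500 | 51.3 |
| green | 0.833 | 55.6 |
| green | 1.33 | 54.3 |
| green | 2.00 | 51.6 |
| green | 2.50 | 50.7 |

(standard deviation of a reading: 0.5 percentage points)



* ranking by amount of J, in percent of the Z charged, from high to low, at 2.5 h (west / south-west / north / north-east)
* the amount of J, in percent of the Z charged of the flask you put first, at 2.5 h
* the amount of J, in percent of the Z charged of the flask you put last, at 2.5 h

We keep a ledger of the Z at 2.5 h, entering none as left over. Each Z is either kept, meaning it reached J, whether it still stands as J or has faded since, or it is lost to E. Let f be the fraction kept. We suppose that J = g·f, with g the share of kept Z still present as J, the same in every flask. We also suppose that lost/kept = s·m, where m is the mean E of the run: the E charged less half of the Z lost. With g shared, the two readings at 2.5 h give the ratio of their f, within their scatter, and we work with that fraction left.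

Green f / teal f = 0.638

First pass, with teal's loss at half its ceiling: teal f = 95.5 %, green f = 60.9 %, green m = 0.732 M, s = 0.877 L mol⁻¹

Second pass: teal f = 97.1 %, green f = 61.9 %, s = 0.836 L mol⁻¹

This s is the selectivity factor, the Z lost per Z kept for each unit of mean E. Teal then gives g = 81.9 %.

With s and g held, f falls as E rises, so J ranks by E: west, north-east, south-west, north. The two ends take the same two passes:

West: f = 93.7 %, then 94.9 %, so J = 77.7 %

North: f = 54.5 %, then 57.4 %, so J = 47.0 %

The forecast gives west > north-east > south-west > north, with 76.5 % and 48 %, on the ground that E “opens a competing loss of Z”; its top stands lower than ours and its low higher.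

The flasks give west > north-east > south-west > north, with west at 77.9 % and north at 47.4 %.

    Z ⇌ X (K = 0.170, k = 4.10 h⁻¹)
    X → J (k = 47.0 h⁻¹)
    Z + E → L (k = 2.20 L mol⁻¹ h⁻¹)
    J ⇌ G (K = 0.290, k = 0.170 h⁻¹)

Our books for north lost 42.6 % of the Z, and north holds 42.0 % as L, the product of the Z + E step. The neighbour is north with 1.7 M of E in place of 1.00 M, all else held. The same two passes with s give f = 41.3 %, then 43.5 %, so we book J at 35.6 % and the loss at 56.5 %. That flask gives J 36.0 % and L 55.8 %, with 84 % of its E left.

Readings and results are simulated with constants of no real substance, and the scatter is random.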